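At early times the initiator is a steady source, because its half-life of 84 s by its own decay is longer than the 25 s run.

all flasks: substrate 0.11 M; initiator 5.1 mol%; time 25 s
- north-east: coupling partner 1.80 equiv
- north-west: coupling partner 3.60 equiv

- part of the substrate that has reacted at the end, north-east
- part of the substrate that has reacted at the end, north-west
- what raising the equivalents of coupling partner from its lowest to its highest value here does to the part of the substrate that has reacted (changes below 5 percentage points count as none) (it falls / it rises / no change)

- in percentages every species weighs as the substrate in it: one ended chains counts as two
- for released group the idle adduct is counted in
- for a step with 2 of a species take k times the square, and two of it per event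
- run time (north-east): 25 s

1. Supply. Each initiator gives two initiating radicals, and each of these turns one substrate into capped initiator and first chain carrier. Carriers therefore start at 9.22 × 10⁻⁵ M/s in both flasks.

2. Carrier level. The first chain carrier takes coupling partner, giving product and second chain carrier; the second chain carrier takes substrate, giving released group and the first chain carrier again. A turn destroys no carrier, and carriers are lost as ended carrier or ended chains. That loss takes 2.48 ms at most, so loss balances supply (a stationary state), and c(first chain carrier) = 1.41 × 10⁻⁷ M.

3. Partner cost. A turn uses one coupling partner, and the released group then binds another as idle adduct, because K1·c(coupling partner) starts at 240 in north-east. The partner cost, the free coupling partner lost per substrate turned over by the chain, is 2.00 at that starting value.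

4. Reach. Equivalents divided by partner cost give the chain's reach at this cost: 90.2 % in north-east, whose charge lies below the cost. This is an estimate for the run and no final limit, since binding is reversible: as free coupling partner thins in north-east, K1·c(coupling partner) falls, and the cost falls with it. North-west holds more than the cost, so there substrate is limiting.

5. Time. Free coupling partner decays pseudo-first-order with time constant 8.23 s. North-east's chain therefore reaches 85.9 %, while north-west reaches 100 % of substrate reacted at 6.65 s.

6. Weak link. Initiating radicals also consume substrate, at no partner cost: 1.89 % of the charge by the end. North-east becomes 87.8 %, so the reckoned trend is a rise of 12 percentage points.

The forecast gave 87 % (82 % to 91 %) for north-east, 100 % (98 % to 100 %) for north-west and "it rises", on the ground that “each turn effectively uses two partner molecules”.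

    coupling partner + released group ⇌ idle adduct, settled at all times (K1 = 1200 /M)
    coupling partner + first chain carrier → product + second chain carrier (k2 = 4.33 × 10⁵ /M/s)
    substrate + initiating radical → capped initiator + first chain carrier (k3 = 3.48 × 10⁶ /M/s)
    substrate + second chain carrier → released group + first chain carrier (k4 = 2.17 × 10⁵ /M/s)
    initiator → 2 initiating radical (k5 = 0.00822 /s)
    first chain carrier → ended carrier (k6 = 403 /s)
    2 first chain carrier → ended chains (k7 = 9 × 10⁸ /M/s)

The simulation gives 87.8 % of the substrate reacted in north-east and 100 % in north-west: it rises, a change of 12 points. North-west ends with 44.9 % of its coupling partner free, and its charge less the partner cost leaves 44.6 %. A neighbour of north-west is charged with 0.900 equiv of coupling partner. Dividing by the partner cost gives a reach of 45.1 %, and the same time factor and capped share bring it to 44.8 %. That neighbour ends with 45.3 % of its substrate reacted.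

The constants used here are invented; the flask was simulated.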